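Read the mass-balance gap in Friday's closed flask as over-reaction product, since reagent + target → over-reaction product stands among the possible steps.

| setting | Friday's | Wednesday's | Monday's | Sunday's | eta | epsilon | beta | alpha |
|---|---|---|---|---|---|---|---|---|
| substrate | 0.97 M | 0.97 M | 0.97 M | 1.9 M | 0.97 M | 0.97 M | 0.97 M | 0.97 M |
| reagent | 1.26 M | 1.26 M | 1.26 M | 1.26 M | 1.26 M | 1.26 M | 1.26 M | 1.26 M |
| free catalyst | 0.97 mM | 0.48 mM | 0.73 mM | 0.97 mM | 0.97 mM | 0.97 mM | 0.97 mM | 0.97 mM |
| remark | run made earlier | run made earlier | run made earlier | run made earlier | a closed flask charged with all of it at once and left for 3.0 h | plug flow through a tube for 3.0 h, no back-mixing | a single well-mixed tank run continuously and read at steady state, 9.00 h in it on average | a single well-mixed tank run continuously and read at steady state, 3.0 h in it on average |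
| time |  |  |  |  | 3.0 h | 3.0 h |  |  |

Friday's run (percent of the substrate charged)

| time / min | target / % | substrate / % |
|---|---|---|
| 25.0 | 4.5 | 95.6 |
| 50.0 | 7.8 | 91.2 |
| 80.0 | 10.9 | 86.8 |
| 120 | 14.6 | 80.7 |

Wednesday's run (percent of the substrate charged)

| time / h | target / % | substrate / % |
|---|---|---|
| 0.417 | 1.8 | 97.6 |
| 1.00 | 4.5 | 94.9 |
| 2.00 | 7.4 | 90.0 |
| 3.00 | 9.4 | 85.6 |

Monday's run (percent of the substrate charged)

| time / h | target / % | substrate / % |
|---|---|---|
| 0.417 | 2.9 | 96.6 |
| 1.00 | 7.0 | 92.1 |
| 2.00 | 11.2 | 85.0 |
| 3.00 | 13.0 | 78.8 |

Sunday's run (percent of the substrate charged)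

| time / h | target / % | substrate / % |
|---|---|---|
| 0.833 | 4.5 | 94.8 |
| 1.50 | 7.3 | 90.5 |
| 2.50 | 9.9 | 85.5 |
| 3.00 | 10.9 | 83.7 |

(readings scatter by 0.3 percentage points)

- percent here means substrate units held: one spent catalyst counts as two
- the stated concentrations are those of everything mixed, before any reaction; amounts are the same in each set-up
- steps thought possible: reagent + free catalyst -> catalyst intermediate A; catalyst intermediate A <-> catalyst intermediate B; catalyst intermediate B -> by-product + catalyst intermediate C; substrate + catalyst intermediate C <-> catalyst intermediate D; catalyst intermediate D <-> catalyst intermediate E; catalyst intermediate E -> free catalyst + target; 2 catalyst intermediate D -> spent catalyst; reagent + target -> over-reaction product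
- the earlier runs were made in a closed, stirred flask

* the set-up with the highest amount of target at the outlet or at the end, in percent of the substrate put in ("none" if the first two lie within 2 percentage points) (eta / epsilon / beta / alpha / none)
* amount of target at the outlet or at the end, in percent of the substrate put in, eta
* amount of target at the outlet or at the end, in percent of the substrate put in, epsilon
* amount of target at the outlet or at the end, in percent of the substrate put in, beta
* amount of target at the outlet or at the end, in percent of the substrate put in, alpha

Between 80.0 min and 120 min the gap grew by 2.4 percentage points, while target averaged 12.8 % and reagent, reckoned from the substrate gone plus the gap, about 1.07 M. From these we define θ, the pseudo-first-order lifetime of target against over-reaction with reagent at its charge: mean target over the growth rate of the gap, scaled from that reagent level to the charge. As a reading with its scatter, θ is 3.00 h.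

Friday's flask lost 19.3 % of its substrate by 120 min. Taking that mean rate as r and holding it fixed, we get rθ = 29.0 %. Our own reckoning for a closed flask or plug flow, at time t, is then rθ(1 − e^(−t/θ)), which gives 18.3 % for eta and epsilon. For a tank with mean stay τ it is rθ·τ/(τ+θ), which gives 21.7 % for beta. So we put beta ahead by 3.4 points, against a margin of 2 points.

The forecast differs: 17.5 % for eta, 17.5 % for epsilon, 16.5 % for beta and 13.4 % for alpha, and its verdict is none: “The top two tie, so best is none.”

The flask gives 17.3 % for eta and epsilon, 21.0 % for beta and 13.2 % for alpha, so the best is beta.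

    reagent + free catalyst → catalyst intermediate A (k = 540 M⁻¹ h⁻¹)
    catalyst intermediate A ⇌ catalyst intermediate B (K = 0.820, k = 12000 h⁻¹)
    catalyst intermediate B → by-product + catalyst intermediate C (k = 4600 h⁻¹)
    substrate + catalyst intermediate C ⇌ catalyst intermediate D (K = 1.60 M⁻¹, k = 440 M⁻¹ h⁻¹)
    catalyst intermediate D ⇌ catalyst intermediate E (K = 2.20, k = 1400 h⁻¹)
    catalyst intermediate E → free catalyst + target (k = 480 h⁻¹)
    2 catalyst intermediate D → spent catalyst (k = 1400 M⁻¹ h⁻¹)
    reagent + target → over-reaction product (k = 0.290 M⁻¹ h⁻¹)

Beta stands 3.7 points above eta, and its tank holds 0.511 M of reagent, less than the charge of 1.26 M. At that reagent level the over-reaction constant of 0.29 M⁻¹ h⁻¹ gives target a lifetime against over-reaction of 6.75 h in beta, beside a mean stay of 9.00 h. On a second flask, epsilon left until 12 h, the closed-flask expression with θ gives 28.5 %, and that flask reads 29.4 %.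

Readings and results come from a simulation with constants of no real substance, and the scatter is random.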